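No earlier run stands at 80 °C, so you cannot read the cold stage of north-west off a table; you have to reckon it.

| flask | substrate | partner | temperature | remark | time |
|---|---|---|---|---|---|
| midnight | 0.10 M | 0.105 M | 85 °C | run made earlier |  |
| dusk | 0.10 M | 0.052 M | 100 °C | run made earlier |  |
| noon | 0.10 M | 0.21 M | 85 °C | run made earlier |  |
| south-west | 0.10 M (fed, over 8.0 d) | 0.105 M | 100 °C | all else is in the flask from the start; the feed brings no volume worth counting | 10 d |
| east | 0.10 M | 0.105 M | 100 °C | everything together at the start | 10 d |
| south | 0.10 M | 0.105 M (fed, over 8.0 d) |  | the addition at 80 °C, then warmed to 100 °C; the feed brings no volume worth counting | 10 d |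
| north | 0.10 M | 0.105 M (in portions, 3, over 8.0 d) | 100 °C | first portion at the start, last at 8.0 d | 10 d |
| north-west | 0.10 M | 0.105 M |  | everything together at the start at 80 °C, warmed to 100 °C at 8.0 d | 10 d |

| run | time / d | side product / % | target / % | substrate / % |
|---|---|---|---|---|
| midnight | 5.00 | 22.2 | 4.6 | 51.5 |
| midnight | 10.0 | 46.4 | 12.0 | 26.4 |
| midnight | 15.0 | 60.9 | 17.2 | 14.2 |
| midnight | 20.0 | 70.5 | 20.6 | 5.7 |
| dusk | 0.625 | 14.1 | 0 | 66.4 |
| dusk | 1.67 | 47.5 | 3.9 | 33.6 |
| dusk | 3.00 | 71.2 | 8.0 | 15.4 |
| dusk | 8.00 | 89.0 | 11.9 | 0 |
| noon | 2.00 | 6.2 | 1.7 | 77.1 |
| noon | 6.00 | 25.6 | 11.7 | 46.8 |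
| noon | 10.0 | 44.2 | 18.9 | 26.8 |
| noon | 15.0 | 53.8 | 26.2 | 13.9 |

(readings scatter by 1 percentage point)

- the analysis behind the earlier runs scatters by 1 percentage point, standard deviation

* the flask that comes out highest in amount of side product, in percent of the substrate charged, or "all alike" when all lie within 1.5 percentage points (south-west / east / south / north / north-west / all alike)
* side product at the end, in percent of the substrate charged, south-west
* side product at the end, in percent of the substrate charged, east
* side product at the end, in percent of the substrate charged, south
* side product at the end, in percent of the substrate charged, north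
* side product at the end, in percent of the substrate charged, north-west

Here is my own reckoning for north-west, as a chain of estimates.

1. The noon run starts with twice the partner of the midnight run, yet at 10.0 d the midnight and noon runs keep substrate at 26.4% and 26.8%. That is a difference of 0.4 percentage points against a scatter of 1 point. So I treat substrate loss as first order and ignore partner, which gives 0.132 d⁻¹ at 85 °C. The dusk reading at 1.67 d gives 0.653 d⁻¹ at 100 °C.

2. Take the logarithm of the rate constant as straight in temperature. The step down to 80 °C is a third of the step between the runs, so the cold constant is 0.0778 d⁻¹.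

3. North-west spends 8.0 d cold and 2.00 d warm, which adds up to 1.93. This sum of rate constant times time over the stages is the substrate clock.

4. Substrate left is e to the minus clock, so 14.5%.

5. In the dusk run at 1.67 d, the unseen gap in the balance stands at 0.446 times the substrate still there. I carry that ratio over, which gives 6.49% unseen and 79.0% finished.

6. Midnight has the same partner charge, and at 10.0 d its side product is 79.5% of finished material (its selectivity). That gives 62.7%.

7. This share is the weak link, because midnight's clock there is 1.32, less than north-west's. At 15.0 d the midnight clock is 1.98, and the share is 78.0%. I commit to 61.6%.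

The forecast prints 72% for south-west, 78% for east, 62.5% for south, 90.5% for north and 61% for north-west, with north highest. On substrate, it reasons the same way as my first step: “Substrate loss is first order and independent of partner”. My figure differs from it by 0.60 points.

The flasks give 77.5% for south-west, 82.5% for east, 66.7% for south, 91.1% for north and 63.7% for north-west, so north stands highest.

    partner → second intermediate (k = 0.0110 h⁻¹, Ea = 121 kJ mol⁻¹)
    open intermediate + second intermediate → target (k = 0.890 M⁻¹ h⁻¹, Ea = 95.0 kJ mol⁻¹)
    open intermediate → side product (k = 0.0690 h⁻¹, Ea = 128 kJ mol⁻¹)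
    substrate → open intermediate (k = 0.0280 h⁻¹, Ea = 122 kJ mol⁻¹)
    2 second intermediate → homo product (k = 0.610 M⁻¹ h⁻¹, Ea = 102 kJ mol⁻¹)
    (constants at 100 °C)

North-west holds substrate 14.6% at 10.0 d, against 14.5% from the clock. Now read north-west earlier, at 6.0 d, while it is still cold. Its clock is 0.467, so you expect 62.7% of the substrate left, and that north-west reading holds 64.7%. At that time north-west has side product at 12.7% and target at 2.65%.

(Readings and results stem from a simulated flask from invented constants.)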